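2.5 mol%: hold your hunch of short chains against that charge of initiator.

in all of them: initiator 2.5 mol%

| run | free monomer | remark | time |
|---|---|---|---|
| dusk | 1.9 M | the very flask that is asked about, followed so far |  |
| spring | 1.3 M | run made earlier |  |
| flask | 1.9 M |  | 8.0 min |

dusk run (percent of the free monomer charged)

| time / s | monomer in chains / % | free monomer / % |
|---|---|---|
| 10.0 | 0 | 97.7 |
| 20.0 | 0 | 93.3 |
| 30.0 | 0 | 91.3 |
| 40.0 | 0 | 88.3 |
| 50.0 | 0.8 | 86.9 |
| 60.0 | 0 | 84.0 |

spring run (percent of the free monomer charged)

| time / min | monomer in chains / % | free monomer / % |
|---|---|---|
| 0.500 | 0.4 | 92.6 |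
| 1.50 | 1.7 | 78.2 |
| 3.00 | 3.2 | 62.3 |
| 4.00 | 2.9 | 52.3 |
| 6.00 | 3.5 | 39.6 |
| 8.00 | 3.9 | 29.9 |

(standard deviation of a reading: 1 percentage point)

- the average divides the monomer in chains by the number of chains begun, living and dead together
- what was read earlier has a scatter of 1 percentage point, one standard deviation
- the earlier runs do not show the number of chains; that part of a forecast is a guess

- average number of monomer units in a chain (chains begun, living or dead) at 8.0 min
- part of the free monomer that has reacted at 8.0 min

Write the initiator's balance: what was charged either still stands, has begun a chain or has ended as something else, so chains begun cannot pass the charge. Spring holds 3.9% in chains at 8.00 min, which gives 1.56 monomer units per initiator charged. This is the initiator floor, monomer in chains divided by initiator charged, and dp cannot lie below it. Dp is the floor divided by the share of initiator that begins chains, and the runs do not show that share. Dusk's chains are still within the scatter, so with spring as a stand-in I commit only to dp of about 1.56 or more, a reading that carries the scatter. For c, spring lost 70.1% by 8.00 min, and dusk at 30.0 s has 91.3% left against spring's 92.6% at that time, a gap close to the scatter of 1 percentage point, so I say slightly more, without much weight.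

The forecast gives dp 2.5 (1.5 to 6) and c 74% (70% to 78%), reasoning “If roughly 70% of it starts chains”.

The simulation gives dp 36.1 and c 70.6%.

    free monomer + initiator → living end + monomer in chains (k = 0.00240 L mol⁻¹ s⁻¹)
    free monomer + living end → monomer in chains + living end, rate k2*[living end]*[free monomer] (k = 0.0740 L mol⁻¹ s⁻¹)
    free monomer + initiator → spent initiator A (k = 0.0370 L mol⁻¹ s⁻¹)
    free monomer → uncatalysed product (k = 0.00230 s⁻¹)
    2 living end → dead end B (k = 0.0380 L mol⁻¹ s⁻¹)

In this flask initiator fell to 3.58% of its charge by 0.800 min, and at the start it turned into spent initiator A at 15 times the rate at which it began chains. With initiator at 0%, living ends took monomer in chains from 3.57% at 4.00 min to 5.50% at 8.00 min, beside 62.8% uncatalysed product. The floor here is 2.20 against dp 36.1, so the share of initiator that began chains is 6.09%. The same flask read at 3.0 min has floor 1.14 against dp 18.8, a share of 6.09%.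

Readings and results stem from a simulated flask from invented constants, noise included.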